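The five-membered ring (C1–C5) is cut at C1–C2 and C4–C5. The C6 oxygen lies α to the ring-fusion CH (C5) and β to the quaternary C1, and the isopropyl carbinol C4 is bonded to C5. The seven-membered ring is therefore read as a β-methyl cycloheptenone (C6=O, C5=C1) and C2–C3–C4 as 1-isopropyl-1-(trimethylsilyl)allene. One TiCl4-promoted Danheiser annulation forms both bonds, the cyclopentene, quaternary C1 and the cis ring fusion. Its precursor is trans-4-silyloxy-3,6-dimethylcyclohept-2-enone, whose pseudoaxial C10 silyloxy group should direct the allene to the opposite face. The C3–C4 alkene that remains later receives the C4 hydroxyl from the convex face.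

Key step: step 10

Remarks
- Locants C1–C10 are those of the target skeleton: C1 quaternary fusion carbon, C4 isopropyl carbinol, C5 fusion CH, C6 aroyloxy carbon, C8=C9 alkene, C10 isovaleryloxy carbon. β is the face of the C1 methyl group. In this numbering the target is 1R,4S,5S,6R,10R.
- The C8 methyl stereocentre of the precursor is sacrificial (it becomes sp2 in step 17) and is placed trans to the C10 silyloxy group. In a half-chair-like cycloheptenone this lets the silyloxy group sit pseudoaxial (no A(1,2) strain with the C1 methyl) while the C8 methyl stays pseudoequatorial, which should sharpen the facial bias of the key step.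
- Assumption: methyl hydrogen (R)-3-methylglutarate is bought enantiopure; it leads directly to this trans series.
- The phenol is carried as its acetate, so the last step is a near-neutral aryl-acetate cleavage. The C10 silyl ether is therefore removed with HF·pyridine and not with basic fluoride.

Step 1
Reactants: 1 methyl hydrogen (R)-3-methylglutarate
Product: 3 methyl (3R)-5-[methoxy(methyl)amino]-3-methyl-5-oxopentanoate, via acyl imidazolide 2 (not isolated)
Conditions: carbonyldiimidazole, CH2Cl2, rt; then MeNH(OMe)·HCl, rt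
Reagents that add atoms: N,O-dimethylhydroxylamine hydrochloride, CNOC.Cl
Why: The acid is activated as the acyl imidazolide and intercepted by the hydroxylamine (Weinreb amide formation), leaving the methyl ester and the methyl-bearing stereocentre untouched.

Step 2
Reactants: 3 methyl (3R)-5-[methoxy(methyl)amino]-3-methyl-5-oxopentanoate; 4 isopropenylmagnesium bromide
Product: 5 methyl (3R)-3,6-dimethyl-5-oxohept-6-enoate
Conditions: THF, −20 → 0 °C; aq. NH4Cl
Reagents that add atoms: none
Why: Weinreb ketone synthesis, in which the chelated tetrahedral adduct survives until quench and the amide reacts ahead of the methyl ester at low temperature.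

Step 3
Reactants: 5 methyl (3R)-3,6-dimethyl-5-oxohept-6-enoate
Product: 6 methyl (3R,5R)-5-hydroxy-3,6-dimethylhept-6-enoate
Conditions: (S)-2-methyl-CBS-oxazaborolidine ((S)-1-methyl-3,3-diphenyltetrahydro-1H,3H-pyrrolo[1,2-c][1,3,2]oxazaborole, 0.2 equiv), BH3·SMe2, THF, −20 °C; MeOH
Reagents that add atoms: none
Why: Corey–Bakshi–Shibata reduction with the isopropenyl group as the large ketone substituent, so the (S)-catalyst should set the (5R)-carbinol (future C10) by reagent control.

Step 4
Reactants: 6 methyl (3R,5R)-5-hydroxy-3,6-dimethylhept-6-enoate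
Product: 7 methyl (3R,5R)-5-[(tert-butyldimethylsilyl)oxy]-3,6-dimethylhept-6-enoate
Conditions: TBSOTf, 2,6-lutidine, CH2Cl2, −78 °C
Reagents that add atoms: tert-butyldimethylsilyl trifluoromethanesulfonate (TBSOTf), CC(C)(C)[Si](C)(C)OS(=O)(=O)C(F)(F)F
Why: Silylation of the secondary allylic alcohol with the silyl triflate is fast at low temperature and forestalls δ-lactonisation onto the methyl ester.

Step 5
Reactants: 7 methyl (3R,5R)-5-[(tert-butyldimethylsilyl)oxy]-3,6-dimethylhept-6-enoate
Product: 8 (3R,5R)-5-[(tert-butyldimethylsilyl)oxy]-N-methoxy-N,3,6-trimethylhept-6-enamide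
Conditions: MeNH(OMe)·HCl, AlMe3, CH2Cl2, 0 °C → rt; aq. Rochelle salt
Reagents that add atoms: N,O-dimethylhydroxylamine hydrochloride, CNOC.Cl
Why: Aminolysis of the methyl ester by the aluminium amide generated in the flask (Weinreb amidation), to which the silyl ether and the alkene are inert.

Step 6
Reactants: 8 (3R,5R)-5-[(tert-butyldimethylsilyl)oxy]-N-methoxy-N,3,6-trimethylhept-6-enamide; 9 vinylmagnesium bromide
Product: 10 (5R,7R)-7-[(tert-butyldimethylsilyl)oxy]-5,8-dimethylnona-1,8-dien-3-one
Conditions: THF, −78 → 0 °C; inverse quench into cold 1 M HCl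
Reagents that add atoms: none
Why: Weinreb ketone synthesis with a vinyl Grignard reagent, the inverse acidic quench keeping the liberated amine from adding to the vinyl ketone.

Step 7
Reactants: 10 (5R,7R)-7-[(tert-butyldimethylsilyl)oxy]-5,8-dimethylnona-1,8-dien-3-one
Product: 11 (4R,6R)-4-[(tert-butyldimethylsilyl)oxy]-3,6-dimethylcyclohept-2-en-1-one (trans)
Conditions: second-generation Hoveyda–Grubbs catalyst, (H2IMes)Cl2Ru(=CH-C6H4-2-OiPr) (5 mol%), toluene (2 mM), 80 °C
Reagents that add atoms: none
Why: Ring-closing metathesis in which the catalyst loads at the monosubstituted enone alkene and closes onto the isopropenyl group, giving the seven-membered trisubstituted enone with loss of ethylene and without touching a stereocentre.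

Step 8
Reactants: 12 3-(trimethylsilyl)prop-2-yn-1-ol
Product: 13 3-(trimethylsilyl)prop-2-yn-1-yl methanesulfonate
Conditions: MsCl, Et3N, CH2Cl2, 0 °C
Reagents that add atoms: methanesulfonyl chloride (MsCl), CS(=O)(=O)Cl
Why: Standard mesylation of a primary propargylic alcohol.

Step 9
Reactants: 13 3-(trimethylsilyl)prop-2-yn-1-yl methanesulfonate; 14 isopropylmagnesium chloride
Product: 15 trimethyl(4-methylpenta-1,2-dien-3-yl)silane [1-isopropyl-1-(trimethylsilyl)allene]
Conditions: CuBr, LiBr, THF, −78 °C → rt
Reagents that add atoms: none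
Why: SN2′ displacement of the propargylic mesylate by the organocopper reagent at the silicon-bearing alkyne carbon, the established entry to 1-substituted 1-silylallenes.

Step 10
Reactants: 11 (4R,6R)-4-[(tert-butyldimethylsilyl)oxy]-3,6-dimethylcyclohept-2-en-1-one; 15 trimethyl(4-methylpenta-1,2-dien-3-yl)silane
Product: 16 cis-fused bicyclic ketone (C6 ketone; C3=C4 alkene with 3-trimethylsilyl and 4-isopropyl; 1β-methyl; 5β-H; 8α-methyl; 10β-silyloxy)
Conditions: TiCl4 (1.5 equiv), 15 (2 equiv), CH2Cl2, −78 °C; H2O
Reagents that add atoms: none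
Why: TiCl4 activates the enone and the CH2 terminus of the allene (remote from silicon) adds to C1 in a Hosomi–Sakurai-type conjugate addition, giving a titanium enolate and a silicon-stabilised vinyl cation; a 1,2-silyl shift moves the charge to the isopropyl-bearing carbon, which is captured by the enolate carbon C5 (Danheiser trimethylsilylcyclopentene annulation, known for cyclic enones). The cyclopentene closes by enolate–vinyl cation collapse, C5 attacking the digonal cationic C4 with the C3=C4 bond ending inside the ring (5-endo closure at the vinyl cation, enolate double bond exocyclic). C1 is set by approach of the allene anti to the pseudoaxial C10 silyloxy group, which leaves the methyl syn to the C10 oxygen; C5 follows because the three-carbon unit bound at C1 can reach C5 only on the same face, which enforces the cis fusion. The step needs facial selectivity (trans-4,6 substitution pattern, allylic C–O bond), regioselectivity in the allene (only the terminus remote from silicon is nucleophilic) and survival of the silyl ether (low temperature, short contact with TiCl4). The β,β-disubstituted acceptor is the demanding element, but Lewis-acid conjugate additions of allyl- and allenylsilanes that create quaternary centres on such enones are established.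

Step 11
Reactants: 16 cis-fused bicyclic ketone with the C3 trimethylsilyl group
Product: 17 cis-fused bicyclic ketone (C6 ketone; C3=C4 alkene with 4-isopropyl; 1β-methyl; 5β-H; 8α-methyl; 10β-silyloxy)
Conditions: CF3CO2H (3 equiv), CH2Cl2, 0 °C; aq. NaHCO3
Reagents that add atoms: none
Why: Ipso-protodesilylation of the vinylsilane, in which protonation at the silicon-bearing C3 gives the tertiary, silicon-stabilised C4 cation that loses silicon, so the alkene stays at C3–C4 while cold, anhydrous, brief exposure spares the silyl ether and the C5 centre.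

Step 12
Reactants: 17 cis-fused bicyclic ketone with the C3=C4 alkene
Product: 18 3β,4β-epoxy ketone (C6 ketone; 4α-isopropyl; 1β-methyl; 5β-H; 8α-methyl; 10β-silyloxy)
Conditions: mCPBA, NaHCO3, CH2Cl2, 0 °C
Reagents that add atoms: 3-chloroperoxybenzoic acid (mCPBA), OOC(=O)c1cccc(Cl)c1
Why: Prilezhaev epoxidation of the trisubstituted alkene on the convex β face, anti to the seven-membered-ring carbon C6 on allylic C5, which sets the C4 oxygen β, the buffer protecting the β,γ-epoxy ketone.

Step 13
Reactants: 18 3β,4β-epoxy ketone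
Product: 19 4β,6α-diol (4α-isopropyl; 1β-methyl; 5β-H; 8α-methyl; 10β-silyloxy)
Conditions: LiEt3BH (4 equiv), THF, −78 °C → rt; aq. NH4Cl
Reagents that add atoms: none
Why: The hydride first reduces the C6 ketone from the β face (the side of H5, away from the isopropyl-bearing C4 on the α side) to give the 6α-alcohol, then opens the epoxide by SN2 attack at the less substituted C3, leaving the tertiary 4β-hydroxyl.

Step 14
Reactants: 19 4β,6α-diol; 20 4-acetoxybenzoyl chloride
Product: 21 6α-(4-acetoxybenzoyl) ester (4β-hydroxy; 10β-silyloxy)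
Conditions: pyridine, DMAP (0.2 equiv), CH2Cl2, 0 °C → rt
Reagents that add atoms: none
Why: DMAP-catalysed acylation is selective for the secondary C6 hydroxyl over the tertiary C4 hydroxyl, and the acid chloride reacts far faster than the aryl acetate can pass on its acetyl group.

Step 15
Reactants: 21 6α-(4-acetoxybenzoyl) ester with the 10β-silyloxy group
Product: 22 4β,10β-diol 6α-(4-acetoxybenzoyl) ester
Conditions: HF·pyridine, THF/pyridine, 0 °C → rt
Reagents that add atoms: none
Why: Fluoride-driven cleavage of the silyl ether under acidic, non-nucleophilic conditions that leave the aryl acetate and the benzoate-type ester intact.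

Step 16
Reactants: 22 4β,10β-diol 6α-(4-acetoxybenzoyl) ester
Product: 23 C10 ketone (4β-hydroxy; 6α-(4-acetoxybenzoyloxy); 8α-methyl)
Conditions: Dess–Martin periodinane, NaHCO3, CH2Cl2, rt
Reagents that add atoms: none
Why: Dess–Martin oxidation of the hindered secondary alcohol under buffered neutral conditions, the tertiary alcohol being unable to react.

Step 17
Reactants: 23 C10 ketone
Product: 26 C8=C9 enone (C10 ketone; 4β-hydroxy; 6α-(4-acetoxybenzoyloxy)), via bis(trimethylsilyl) enol ether 24 (not isolated), via C4-silylated enone 25 (not isolated)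
Conditions: TMSOTf, Et3N, CH2Cl2, 0 °C; Pd(OAc)2 (1.1 equiv), MeCN, rt; 1 M HCl, THF, 0 °C
Reagents that add atoms: none
Why: Saegusa–Ito dehydrogenation, in which the ketone can enolise only toward C9 (C1 is quaternary), Pd(OAc)2 turns the silyl enol ether into a palladium enolate whose β-hydride elimination at C8 gives the enone and erases the sacrificial C8 centre, and dilute acid frees the C4 hydroxyl that was silylated in passing.

Step 18
Reactants: 26 C8=C9 enone
Product: 27 10β-allylic alcohol (4β-hydroxy; 6α-(4-acetoxybenzoyloxy))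
Conditions: (S)-2-methyl-CBS-oxazaborolidine (1 equiv), BH3·SMe2 (2 equiv), THF, −40 → −20 °C; MeOH
Reagents that add atoms: none
Why: Corey–Bakshi–Shibata 1,2-reduction with the quaternary C1 as the large substituent, so the (S)-catalyst should deliver hydride to the α face and restore the 10β (10R) carbinol by reagent control.

Step 19
Reactants: 27 10β-allylic alcohol; 28 3-methylbutanoyl chloride (isovaleryl chloride)
Product: 29 10β-isovalerate 6α-(4-acetoxybenzoate) (4β-hydroxy)
Conditions: pyridine, DMAP (0.2 equiv), CH2Cl2, 0 °C → rt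
Reagents that add atoms: none
Why: DMAP-catalysed acylation of the secondary allylic alcohol, the tertiary C4 hydroxyl staying free.

Step 20
Reactants: 29 10β-isovalerate 6α-(4-acetoxybenzoate)
Product: 30 CNP0086724.1
Conditions: NH4OAc, MeOH/H2O (4:1), rt
Reagents that add atoms: none
Why: The aryl acetate is an activated ester (electron-poor phenoxide leaving group) and undergoes ammonium acetate-mediated methanolysis under near-neutral conditions that leave the two alkyl esters untouched.

Compound list
1 | methyl hydrogen (R)-3-methylglutarate [(3R)-5-methoxy-3-methyl-5-oxopentanoic acid] | COC(=O)C[C@H](C)CC(=O)O | starting material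
2 | methyl (3R)-5-(1H-imidazol-1-yl)-3-methyl-5-oxopentanoate (acyl imidazolide) | COC(=O)C[C@H](C)CC(=O)n1ccnc1 | intermediate
3 | methyl (3R)-5-[methoxy(methyl)amino]-3-methyl-5-oxopentanoate | COC(=O)C[C@H](C)CC(=O)N(C)OC | intermediate
4 | isopropenylmagnesium bromide | C=C(C)[Mg]Br | starting material
5 | methyl (3R)-3,6-dimethyl-5-oxohept-6-enoate | COC(=O)C[C@H](C)CC(=O)C(C)=C | intermediate
6 | methyl (3R,5R)-5-hydroxy-3,6-dimethylhept-6-enoate | COC(=O)C[C@H](C)C[C@@H](O)C(C)=C | intermediate
7 | methyl (3R,5R)-5-[(tert-butyldimethylsilyl)oxy]-3,6-dimethylhept-6-enoate | COC(=O)C[C@H](C)C[C@@H](O[Si](C)(C)C(C)(C)C)C(C)=C | intermediate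
8 | (3R,5R)-5-[(tert-butyldimethylsilyl)oxy]-N-methoxy-N,3,6-trimethylhept-6-enamide | CON(C)C(=O)C[C@H](C)C[C@@H](O[Si](C)(C)C(C)(C)C)C(C)=C | intermediate
9 | vinylmagnesium bromide | C=C[Mg]Br | starting material
10 | (5R,7R)-7-[(tert-butyldimethylsilyl)oxy]-5,8-dimethylnona-1,8-dien-3-one | C=CC(=O)C[C@H](C)C[C@@H](O[Si](C)(C)C(C)(C)C)C(C)=C | intermediate
11 | (4R,6R)-4-[(tert-butyldimethylsilyl)oxy]-3,6-dimethylcyclohept-2-en-1-one (trans) | C[C@@H]1C[C@@H](O[Si](C)(C)C(C)(C)C)C(C)=CC(=O)C1 | intermediate
12 | 3-(trimethylsilyl)prop-2-yn-1-ol | C[Si](C)(C)C#CCO | starting material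
13 | 3-(trimethylsilyl)prop-2-yn-1-yl methanesulfonate | C[Si](C)(C)C#CCOS(C)(=O)=O | intermediate
14 | isopropylmagnesium chloride | CC(C)[Mg]Cl | starting material
15 | trimethyl(4-methylpenta-1,2-dien-3-yl)silane [1-isopropyl-1-(trimethylsilyl)allene] | C=C=C(C(C)C)[Si](C)(C)C | intermediate
16 | cis-fused bicyclic ketone: 6-oxo, C3=C4, 3-(trimethylsilyl), 4-isopropyl, 1β-methyl, 5β-H, 8α-methyl, 10β-[(tert-butyldimethylsilyl)oxy] | C[C@@H]1C[C@@H](O[Si](C)(C)C(C)(C)C)[C@]2(C)CC([Si](C)(C)C)=C(C(C)C)[C@@H]2C(=O)C1 | intermediate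
17 | cis-fused bicyclic ketone: 6-oxo, C3=C4, 4-isopropyl, 1β-methyl, 5β-H, 8α-methyl, 10β-[(tert-butyldimethylsilyl)oxy] | C[C@@H]1C[C@@H](O[Si](C)(C)C(C)(C)C)[C@]2(C)CC=C(C(C)C)[C@@H]2C(=O)C1 | intermediate
18 | 3β,4β-epoxy ketone: 6-oxo, 4α-isopropyl, 1β-methyl, 5β-H, 8α-methyl, 10β-[(tert-butyldimethylsilyl)oxy] | C[C@@H]1C[C@@H](O[Si](C)(C)C(C)(C)C)[C@]2(C)C[C@H]3O[C@@]3(C(C)C)[C@@H]2C(=O)C1 | intermediate
19 | 4β,6α-diol: 4α-isopropyl, 1β-methyl, 5β-H, 8α-methyl, 10β-[(tert-butyldimethylsilyl)oxy] | C[C@@H]1C[C@@H](O[Si](C)(C)C(C)(C)C)[C@]2(C)CC[C@](O)(C(C)C)[C@@H]2[C@H](O)C1 | intermediate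
20 | 4-acetoxybenzoyl chloride | CC(=O)Oc1ccc(cc1)C(Cl)=O | starting material
21 | 6α-(4-acetoxybenzoyloxy)-4β-hydroxy-10β-[(tert-butyldimethylsilyl)oxy] compound (8α-methyl) | C[C@@H]1C[C@@H](O[Si](C)(C)C(C)(C)C)[C@]2(C)CC[C@](O)(C(C)C)[C@@H]2[C@H](OC(=O)c2ccc(OC(C)=O)cc2)C1 | intermediate
22 | 6α-(4-acetoxybenzoyloxy)-4β,10β-diol (8α-methyl) | C[C@@H]1C[C@@H](O)[C@]2(C)CC[C@](O)(C(C)C)[C@@H]2[C@H](OC(=O)c2ccc(OC(C)=O)cc2)C1 | intermediate
23 | 6α-(4-acetoxybenzoyloxy)-4β-hydroxy-10-ketone (8α-methyl) | C[C@@H]1CC(=O)[C@]2(C)CC[C@](O)(C(C)C)[C@@H]2[C@H](OC(=O)c2ccc(OC(C)=O)cc2)C1 | intermediate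
24 | C9=C10 trimethylsilyl enol ether with 4β-trimethylsilyloxy group | C[C@@H]1C=C(O[Si](C)(C)C)[C@]2(C)CC[C@](O[Si](C)(C)C)(C(C)C)[C@@H]2[C@H](OC(=O)c2ccc(OC(C)=O)cc2)C1 | intermediate
25 | C8=C9 enone (10-oxo) with 4β-trimethylsilyloxy group | CC1=CC(=O)[C@]2(C)CC[C@](O[Si](C)(C)C)(C(C)C)[C@@H]2[C@H](OC(=O)c2ccc(OC(C)=O)cc2)C1 | intermediate
26 | C8=C9 enone (10-oxo), 4β-hydroxy, 6α-(4-acetoxybenzoyloxy) | CC1=CC(=O)[C@]2(C)CC[C@](O)(C(C)C)[C@@H]2[C@H](OC(=O)c2ccc(OC(C)=O)cc2)C1 | intermediate
27 | 10β-allylic alcohol, 4β-hydroxy, 6α-(4-acetoxybenzoyloxy), C8=C9 | CC1=C[C@@H](O)[C@]2(C)CC[C@](O)(C(C)C)[C@@H]2[C@H](OC(=O)c2ccc(OC(C)=O)cc2)C1 | intermediate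
28 | 3-methylbutanoyl chloride (isovaleryl chloride) | CC(C)CC(Cl)=O | starting material
29 | 10β-(3-methylbutanoyloxy)-6α-(4-acetoxybenzoyloxy)-4β-hydroxy compound, C8=C9 | CC1=C[C@@H](OC(=O)CC(C)C)[C@]2(C)CC[C@](O)(C(C)C)[C@@H]2[C@H](OC(=O)c2ccc(OC(C)=O)cc2)C1 | intermediate
30 | CNP0086724.1: 10β-(3-methylbutanoyloxy)-6α-(4-hydroxybenzoyloxy)-4β-hydroxy-4α-isopropyl-1β,8-dimethyl-5βH-bicyclo[5.3.0]dec-8-ene (target numbering; 1R,4S,5S,6R,10R) | CC1=C[C@@H](OC(=O)CC(C)C)[C@]2(C)CC[C@](O)(C(C)C)[C@@H]2[C@H](OC(=O)c2ccc(O)cc2)C1 | target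

Total step count: 20. Longest linear sequence: 18 steps (steps 1–7 and 10–20); the allene arm (steps 8–9) joins at step 10.

Steps most likely to fail

1. Step 10 (annulation). Attack at the congested C1 next to the silyloxy carbon may be slow or poorly face-selective. Silicon may be lost from the vinyl cation before ring closure, which stops the reaction at the open-chain propargyl ketone. The isopropyl methine hydrogen may shift to the cation, and the Lewis acid may strip the silyl ether. The fallback sets out from 11 and comes back at 17, building the two bonds one after the other. Enone 11 is treated with commercial allenyltributylstannane and TBSOTf (CH2Cl2, −78 °C), a conjugate propargylation anti to the silyloxy group that traps the enolate regiospecifically as the propargylated bis-silyl enol ether F1. The terminal alkyne is iodinated (N-iodosuccinimide, AgNO3 cat., DMF) to the iodoalkyne silyl enol ether F2. Ph3PAuCl/AgBF4 in CH2Cl2/MeOH then closes the ring by 5-endo-dig attack of the enol ether carbon C5 on the activated alkyne, giving the cis-fused C4 vinyl iodide ketone F3. Negishi coupling with isopropylzinc bromide (PdCl2(dppf), THF) installs the isopropyl group and returns 17.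

2. Step 18 (C10 reduction). The inherent facial bias of the bicyclic enone may oppose the catalyst, so hydride may arrive mainly on the β face and give the 10α-alcohol, or selectivity may be low. The fallback sets out from 26 and comes back at 29, using inversion in place of selection. Enone 26 is reduced under substrate control (NaBH4, CeCl3·7H2O, MeOH, −78 °C) to the 10α-allylic alcohol F4. Mitsunobu esterification of F4 with 3-methylbutanoic acid (PPh3, diisopropyl azodicarboxylate, toluene, 0 °C → rt) inverts C10 and gives 29 directly.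

3. Step 13 (double reduction). Hydride may reach C6 from the α face. The C6 alkoxide may open the epoxide intramolecularly at C3 before hydride does, or opening of the hindered epoxide may stall. The fallback sets out from 17 and comes back at 19, avoiding the epoxide. Alkene ketone 17 undergoes Mukaiyama hydration (Co(acac)2, PhSiH3, O2, THF, rt): hydrogen-atom transfer to C3 and capture of the tertiary C4 radical by oxygen on the convex face give the 4β-hydroxy C6 ketone F5. Evans–Saksena reduction of F5 (Me4NBH(OAc)3, MeCN/AcOH, −20 °C) delivers hydride from the C4-bound borate to the β face of C6 and returns diol 19.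

Further compounds
F1 | step 10 | propargylated bis-silyl enol ether: C6 tert-butyldimethylsilyl enol ether (C5=C6), 1β-methyl, 1α-(prop-2-ynyl), 8α-methyl, 10β-[(tert-butyldimethylsilyl)oxy] | C[C@@H]1C[C@@H](O[Si](C)(C)C(C)(C)C)[C@](C)(CC#C)C=C(O[Si](C)(C)C(C)(C)C)C1
F2 | step 10 | iodoalkyne silyl enol ether: as F1 with a 1α-(3-iodoprop-2-ynyl) group | C[C@@H]1C[C@@H](O[Si](C)(C)C(C)(C)C)[C@](C)(CC#CI)C=C(O[Si](C)(C)C(C)(C)C)C1
F3 | step 10 | cis-fused C4 vinyl iodide ketone: 6-oxo, C3=C4, 4-iodo, 1β-methyl, 5β-H, 8α-methyl, 10β-[(tert-butyldimethylsilyl)oxy] | C[C@@H]1C[C@@H](O[Si](C)(C)C(C)(C)C)[C@]2(C)CC=C(I)[C@@H]2C(=O)C1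
F4 | step 18 | 10α-allylic alcohol (C10 epimer of 27) | CC1=C[C@H](O)[C@]2(C)CC[C@](O)(C(C)C)[C@@H]2[C@H](OC(=O)c2ccc(OC(C)=O)cc2)C1
F5 | step 13 | 4β-hydroxy C6 ketone: 4α-isopropyl, 1β-methyl, 5β-H, 8α-methyl, 10β-[(tert-butyldimethylsilyl)oxy] | C[C@@H]1C[C@@H](O[Si](C)(C)C(C)(C)C)[C@]2(C)CC[C@](O)(C(C)C)[C@@H]2C(=O)C1
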